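A direct plan would buy the finished arene: 2,3-dihydroxybenzoic acid A1 would be converted with KHCO3 in DMF into its potassium salt A2, and A2 would be O-alkylated with 1-bromodocosane A3 at 60 °C to give the target ester in one step.
Its weakest operations would be these:
- The carboxylate alkylation of A2 by A3 would rest on a pKa gap alone. The 3-hydroxyl, which is not hydrogen-bonded to the carbonyl, would compete as an O-nucleophile whenever base or temperature drifted, and the waxy bromide A3 would react slowly, so phenol O-alkylation products of nearly the same polarity would have to be crystallised away.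
- The long heating of the unprotected catechol of A1 and A2 with base would invite autoxidation, and it is the operation one would least wish to run on valuable material. Protecting and deprotecting the diol would add two steps with no gain in complexity.
- The excess A1 would have to be separated from a product that is itself an acidic phenol. As strategy, no ring bond, ring closure or stereocentre would be made or controlled, because the whole 1,2,3-pattern would be purchased.

Plan of the new route
The retrosynthesis first cuts the two O–H bonds (to O–SiMe3), then in one operation the ring bonds C1–C2 and C3–C4 of the benzene ring, and last the acyl–oxygen bond of the ester, at the stage of a 2-pyrone.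
C1, C4, C5, C6 and the ester become docosyl 2-oxo-2H-pyran-3-carboxylate, whose O1–C2(=O) bridge leaves as CO2; C2 and C3 with both oxygens become tris(trimethylsiloxy)ethylene, a dihydroxyacetylene equivalent.
The enabling feature is the vicinal C2–OH/C3–OH pair next to the ester-bearing C1: an electron-rich enediol C2 unit beside an acceptor-substituted C4 diene unit. Both dienophile carbons carry oxygen, so either orientation gives the same arene.
Order of rings: the 2-pyrone ring is bought, and the benzene ring (the only ring of the target) arises from it last, with the docosyl ester already in place.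
No phenol competes with a carboxylate, no free catechol meets base or heat (it is unveiled by dilute acid at 20 °C), and the substitution pattern is built, not purchased.
Key step: step 2

Remark: the target has no stereocentre; methyl 2-oxo-2H-pyran-3-carboxylate, 1-docosanol and tris(trimethylsiloxy)ethylene are taken as catalogue chemicals.

Step 1
Reactants: 1 methyl 2-oxo-2H-pyran-3-carboxylate; 2 1-docosanol
Product: 3 docosyl 2-oxo-2H-pyran-3-carboxylate
Conditions: 1 (1.3 equiv), 2 (1.0 equiv), TsOH·H2O (10 mol %), PhMe, reflux through 5 Å molecular sieves (Soxhlet), N2; silica chromatography (removes TsOH), recrystallisation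
Reagents that add atoms: none
Why: Acid-catalysed transesterification of a methyl ester with a primary alcohol, driven by trapping methanol on the sieves; the 2-pyrone tolerates Brønsted acid, any reversible opening at the lactone carbonyl or addition at C6 should reclose to the same pyrone, and no stereocentre is involved.

Step 2
Reactants: 3 docosyl 2-oxo-2H-pyran-3-carboxylate; 4 tris(trimethylsiloxy)ethylene [1,1,2-tris(trimethylsilyloxy)ethene]
Product: 7 docosyl 2,3-bis(trimethylsilyloxy)benzoate, via bicyclic lactone 5 (not isolated), via cyclohexadiene 6 (not isolated)
Conditions: 4 (2.5 equiv), PhMe (0.3 M), 110 °C, Ar, 24 h; evaporation under high vacuum, crude used directly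
Reagents that add atoms: none
Why: Proposed new method: the electron-poor diene of 3 (C3–C6 of the 2-pyrone, activated by the C3 ester and the lactone carbonyl) should add the electron-rich, tri-oxygenated alkene 4 in an inverse-electron-demand [4+2] cycloaddition to the 2-oxabicyclo[2.2.2]octenone 5, which loses CO2 by retro-Diels–Alder reaction to the cyclohexadiene 6, and 6 aromatises by 1,2-elimination of trimethylsilanol from its silyl ketal carbon. The closest known reaction type is the thermal salicylate annulation of 3-alkoxycarbonyl-2-pyrones with 1,1-dialkoxyethylenes (cycloaddition, loss of CO2, loss of alcohol); new here is a ketene bis(silyl) acetal that carries a third silyloxy group on its other carbon and so acts as a dihydroxyacetylene equivalent. The benzene ring (ring A) is closed by intermolecular [4+2] cycloaddition, which forms C1–C2 and C3–C4 of the arene in one operation with the pyrone ring as a sacrificial template. The stereocentres of 5 and 6 are transient and are erased on aromatisation, so neither endo/exo nor facial selectivity matters, and regioselectivity is not needed because both carbons of 4 carry oxygen and either orientation converges on 7. The step does need cycloaddition to win over an open-chain conjugate addition with silyl transfer; the absence of Lewis acid and fluoride and the non-polar solvent should secure this, and a zwitterion formed by attack at C6 (malonate-type anion at C3, silyloxocarbenium ion on the other carbon) can still collapse to the same bicycle 5. The oxidation level is fixed by the reagent, since 6 can aromatise only by losing one of its three silyloxy groups, so both catechol oxygens are retained.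

Step 3
Reactants: 7 docosyl 2,3-bis(trimethylsilyloxy)benzoate
Product: 8 Gentiside J (docosyl 2,3-dihydroxybenzoate)
Conditions: 1 M aq. HCl, THF, 0 → 20 °C, N2, 1 h; EtOAc extraction, recrystallisation (hexane/EtOAc)
Reagents that add atoms: none
Why: Acid-catalysed hydrolysis of aryl trimethylsilyl ethers (cleavage at silicon) should leave the alkyl benzoate untouched and keep the catechol protonated and so not prone to autoxidation; any 6 that survived step 2 should converge on 8 under the same conditions by ketal hydrolysis and enolisation, and no stereocentre is involved.

Compound list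
1 | methyl 2-oxo-2H-pyran-3-carboxylate | COC(=O)C1=CC=COC1=O | starting material
2 | 1-docosanol | CCCCCCCCCCCCCCCCCCCCCCO | starting material
3 | docosyl 2-oxo-2H-pyran-3-carboxylate | CCCCCCCCCCCCCCCCCCCCCCOC(=O)C1=CC=COC1=O | intermediate
4 | tris(trimethylsiloxy)ethylene, 1,1,2-tris(trimethylsilyloxy)ethene | C[Si](C)(C)OC=C(O[Si](C)(C)C)O[Si](C)(C)C | starting material
5 | docosyl 3-oxo-7,8,8-tris(trimethylsilyloxy)-2-oxabicyclo[2.2.2]oct-5-ene-4-carboxylate (racemic, both C7 epimers) | CCCCCCCCCCCCCCCCCCCCCCOC(=O)C12C=CC(OC1=O)C(O[Si](C)(C)C)C2(O[Si](C)(C)C)O[Si](C)(C)C | intermediate
6 | docosyl 5,6,6-tris(trimethylsilyloxy)cyclohexa-1,3-diene-1-carboxylate (racemic) | CCCCCCCCCCCCCCCCCCCCCCOC(=O)C1=CC=CC(O[Si](C)(C)C)C1(O[Si](C)(C)C)O[Si](C)(C)C | intermediate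
7 | docosyl 2,3-bis(trimethylsilyloxy)benzoate | CCCCCCCCCCCCCCCCCCCCCCOC(=O)c1cccc(O[Si](C)(C)C)c1O[Si](C)(C)C | intermediate
8 | Gentiside J, docosyl 2,3-dihydroxybenzoate | CCCCCCCCCCCCCCCCCCCCCCOC(=O)c1cccc(O)c1O | target

Total step count: 3. Longest linear sequence: 3 steps (1 → 3 → 7 → 8).

Steps most likely to fail

Step 2 (key step, proposed method). The silyl ketene acetal may add as a conjugate donor with silyl transfer instead of undergoing cycloaddition, or be lost by protodesilylation or thermal O-to-C silyl migration, so that the arene ring never closes. The fallback uses known chemistry and another ring construction; it sets out from 2 and comes back to the route at 8, bypassing 3 to 7. Compound 2 would be heated with commercial ethyl 4-(benzyloxy)-3-oxobutanoate in toluene at reflux with distillation of ethanol (β-keto ester transesterification by way of the acylketene) to give docosyl 4-(benzyloxy)-3-oxobutanoate F1. Silylation (Me3SiCl, Et3N, PhMe, 20 °C) would give the silyl enol ether docosyl 4-(benzyloxy)-3-(trimethylsilyloxy)but-2-enoate F2, and γ-deprotonation with O-silylation (LiN(iPr)2, THF, −78 °C; Me3SiCl) would give the 1,3-bis(silyl enol ether) 4-(benzyloxy)-1-(docosyloxy)-1,3-bis(trimethylsilyloxy)buta-1,3-diene F3. A Chan-type formal [3+3] cyclocondensation of F3 with 1,1,3,3-tetramethoxypropane (Me3SiOTf, 10 mol %, CH2Cl2, −78 → 20 °C) would join C4 and C2 of the diene to the two acetal carbons and, after loss of methanol, give docosyl 3-(benzyloxy)-2-hydroxybenzoate F4. Hydrogenolysis of the benzyl ether (H2, Pd/C, EtOAc, 20 °C) would then give 8.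

Step 1. The alcohol may attack C6 or the lactone carbonyl of the electrophilic pyrone (ring opening, oligomeric material) in competition with exchange at the ester, or the exchange may stay incomplete. The fallback builds the pyrone ring on the docosyl ester; it sets out from 2 and comes back at 3. Fischer esterification of malonic acid with 2 (2 equiv, TsOH·H2O, PhMe, Dean–Stark) would give didocosyl malonate F5. Condensation of F5 with 1,1,3,3-tetramethoxypropane (ZnCl2 cat., Ac2O, 100 °C) would give didocosyl 2-[(E)-3-methoxyprop-2-en-1-ylidene]malonate F6. Acid-mediated enol ether hydrolysis and lactonisation (TsOH·H2O, wet PhMe, 80 °C; the enol ether geometry equilibrates through its protonated form) would close the 2-pyrone with loss of one docosanol (recovered) and give 3. The two esters of F6 are identical, so no selectivity question arises.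

Step 3. The free catechol may autoxidise during aqueous work-up and purification, or hydrolysis may stop at mono-silyl ethers that co-crystallise. The fallback purifies a protected form before the phenols are set free; it sets out from 7 and comes back at 8. Desilylative acetylation of crude 7 (KF, Ac2O, MeCN, 20 °C; each aryloxide is trapped as it is released) would give the air-stable, crystallisable docosyl 2,3-diacetoxybenzoate F7. After recrystallisation, acid-catalysed methanolysis of the two aryl acetates of F7 (AcCl cat., MeOH/THF, 20 °C), which are far more labile than the long-chain alkyl benzoate, would give 8.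

Further compounds
F1 | step 2 | docosyl 4-(benzyloxy)-3-oxobutanoate | CCCCCCCCCCCCCCCCCCCCCCOC(=O)CC(=O)COCc1ccccc1
F2 | step 2 | docosyl 4-(benzyloxy)-3-(trimethylsilyloxy)but-2-enoate (mixture of geometric isomers) | CCCCCCCCCCCCCCCCCCCCCCOC(=O)C=C(COCc1ccccc1)O[Si](C)(C)C
F3 | step 2 | 4-(benzyloxy)-1-(docosyloxy)-1,3-bis(trimethylsilyloxy)buta-1,3-diene (mixture of geometric isomers) | CCCCCCCCCCCCCCCCCCCCCCOC(O[Si](C)(C)C)=CC(O[Si](C)(C)C)=COCc1ccccc1
F4 | step 2 | docosyl 3-(benzyloxy)-2-hydroxybenzoate | CCCCCCCCCCCCCCCCCCCCCCOC(=O)c1cccc(OCc2ccccc2)c1O
F5 | step 1 | didocosyl malonate | CCCCCCCCCCCCCCCCCCCCCCOC(=O)CC(=O)OCCCCCCCCCCCCCCCCCCCCCC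
F6 | step 1 | didocosyl 2-[(E)-3-methoxyprop-2-en-1-ylidene]malonate | CCCCCCCCCCCCCCCCCCCCCCOC(=O)C(=C/C=C/OC)C(=O)OCCCCCCCCCCCCCCCCCCCCCC
F7 | step 3 | docosyl 2,3-diacetoxybenzoate | CCCCCCCCCCCCCCCCCCCCCCOC(=O)c1cccc(OC(C)=O)c1OC(C)=O
A1 | direct plan | 2,3-dihydroxybenzoic acid | OC(=O)c1cccc(O)c1O
A2 | direct plan | potassium 2,3-dihydroxybenzoate | [K+].[O-]C(=O)c1cccc(O)c1O
A3 | direct plan | 1-bromodocosane | CCCCCCCCCCCCCCCCCCCCCCBr
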